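**Retrosynthetic overview**
- Feature: in ring A, C1 (side chain), C3 (OMe) and C5 (OH) carry carbon or oxygen in the 1,3,5-pattern of a folded poly-β-carbonyl chain, and C2 between them carries an extra, hindered oxygen (OAc). The plan keeps a carbon substituent on C2 through ring formation and exchanges it for oxygen late.
- Endgame: diacetate and free C5 phenol from a benzyl-protected phenol, made by Dakin oxidation of a 4-benzyloxy-2-methoxy-6-alkylbenzaldehyde; the aldehyde comes from half-reduction of an acetonide-masked resorcylate (a benzodioxinone).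
- Ring A, the only ring built, is closed at the C1–C2 bond by amine-mediated aldol aromatisation of a 6-(2,4-dioxoalkyl)dioxinone carrying the (R)-silyloxy chain.
- The diketo-dioxinone is cut at the future C1–C6 bond: Claisen-type acylation of the dianion of 6-(2-oxopropyl)dioxinone by an (R)-3-silyloxy Weinreb amide.
- The stereocentre comes from asymmetric hydrogenation of methyl 3-oxohexadecanoate (tetradecanoyl chloride plus Meldrum's acid).

Key step: step 7

Remark: ring A of the target is numbered C1 (side chain), C2 (OAc), C3 (OMe), C4 (H), C5 (OH), C6 (H); the lithium amide bases are taken as commercial solutions.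

**Route**

Step 1
Reactants: 1 tetradecanoyl chloride; 2 2,2-dimethyl-1,3-dioxane-4,6-dione (Meldrum's acid)
Product: 4 methyl 3-oxohexadecanoate, via acyl Meldrum's acid 3 (not isolated)
Conditions: pyridine (2 equiv), CH2Cl2, 0 °C → rt; dilute HCl wash; then MeOH, reflux
Reagents that add atoms: methanol, CO
Why: C-acylation of the cyclic malonate followed by methanolysis of the acyl derivative with loss of acetone and CO2 (Oikawa–Yonemitsu β-keto ester synthesis) is a standard entry to long-chain 3-oxo esters.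

Step 2
Reactants: 4 methyl 3-oxohexadecanoate
Product: 5 methyl (3R)-3-hydroxyhexadecanoate
Conditions: H2 (10 bar), RuCl2[(R)-BINAP] (0.5 mol%), MeOH, 60 °C
Reagents that add atoms: none
Why: Noyori asymmetric hydrogenation: the ester carbonyl chelates ruthenium and the (R)-BINAP ligand should deliver hydrogen to the ketone face that gives the (3R)-alcohol, the sense established for simple 3-oxoalkanoates.

Step 3
Reactants: 5 methyl (3R)-3-hydroxyhexadecanoate
Product: 6 methyl (3R)-3-(triisopropylsilyloxy)hexadecanoate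
Conditions: TIPSOTf, 2,6-lutidine, CH2Cl2, 0 °C → rt
Reagents that add atoms: triisopropylsilyl trifluoromethanesulfonate, CC(C)[Si](C(C)C)(C(C)C)OS(=O)(=O)C(F)(F)F
Why: Silylation of the secondary alcohol with the silyl triflate and a hindered pyridine base is fast at 0 °C, and the bulky silyl ether is chosen to resist the bases, hydride and carbonate used later.

Step 4
Reactants: 6 methyl (3R)-3-(triisopropylsilyloxy)hexadecanoate
Product: 7 (3R)-N-methoxy-N-methyl-3-(triisopropylsilyloxy)hexadecanamide
Conditions: MeNH(OMe)·HCl (1.5 equiv), i-PrMgCl (3 equiv), THF, −20 → 0 °C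
Reagents that add atoms: N,O-dimethylhydroxylamine hydrochloride, CNOC.Cl
Why: Aminolysis of the methyl ester by the chloromagnesium amide formed from the hydroxylamine salt and i-PrMgCl (Weinreb amide synthesis) proceeds below 0 °C without enolising the ester, so the β-silyloxy group should not be eliminated.

Step 5
Reactants: 8 2,2,6-trimethyl-4H-1,3-dioxin-4-one
Product: 10 2,2-dimethyl-6-(2-oxopropyl)-4H-1,3-dioxin-4-one, via lithium dienolate 9 (not isolated)
Conditions: LiN(SiMe3)2, THF, −78 °C; then AcCl (0.5 equiv), −78 °C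
Reagents that add atoms: acetyl chloride, CC(Cl)=O
Why: Kinetic γ-deprotonation of the dioxinone gives dienolate 9, which is C-acylated at its exocyclic carbon by acetyl chloride (Claisen-type acylation), two equivalents of enolate being used per acetyl chloride because the product is the stronger acid.

Step 6
Reactants: 10 2,2-dimethyl-6-(2-oxopropyl)-4H-1,3-dioxin-4-one; 7 (3R)-N-methoxy-N-methyl-3-(triisopropylsilyloxy)hexadecanamide
Product: 12 6-[(6R)-2,4-dioxo-6-(triisopropylsilyloxy)nonadecyl]-2,2-dimethyl-4H-1,3-dioxin-4-one, via dilithium dianion 11 (not isolated)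
Conditions: LiN(i-Pr)2 (2.1 equiv per 10), THF, −78 °C; then 7 (0.5 equiv), −78 → −40 °C; 1 M HCl to pH 3, 0 °C; used promptly
Reagents that add atoms: none
Why: The dianion reacts at its terminal, less stabilised carbon with the Weinreb amide (crossed Claisen-type C-acylation), and since this amide transfers its acyl group only once the 1,3-diketone should be obtained after a cold acidic quench.

Step 7
Reactants: 12 6-[(6R)-2,4-dioxo-6-(triisopropylsilyloxy)nonadecyl]-2,2-dimethyl-4H-1,3-dioxin-4-one
Product: 14 7-hydroxy-2,2-dimethyl-5-[(2R)-2-(triisopropylsilyloxy)pentadecyl]-4H-1,3-benzodioxin-4-one, via aldol adduct 13 (not isolated)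
Conditions: Et3N (3 equiv), CH2Cl2, 0 °C → rt
Reagents that add atoms: none
Why: Triethylamine deprotonates the C1 methylene of the side chain, which is flanked by the C2 ketone and the dioxinone, and the resulting dienolate attacks the C4 ketone through the dioxinone α-carbon (dioxinone C5) in an intramolecular aldol addition to give carbinol 13, which loses water and enolises at the remaining ketone to give the phenol of 14. The closest known reaction type is the amine-mediated aldol aromatisation of 6-(2,4-dioxoalkyl)-1,3-dioxin-4-ones to acetonide-masked resorcylates, a laboratory copy of polyketide folding. Ring A closes in a 6-exo-trig mode at the ketone carbonyl, with the nucleophilic carbon and the adjacent C=C unit of the dienolate lying inside the new ring. No stereocentre is set: the two sp3 centres of 13 disappear on aromatisation and the silyloxy-bearing carbon is a spectator. The step needs C–C closure at the C4 ketone in preference to closure through the enol oxygen (pyranone), Claisen attack of C3 on the dioxinone carbonyl, or E1cB loss of the β-silyloxy group; the weak amine base, the low electrophilicity of the acetal-flanked ester carbonyl, the bulk of the triisopropylsilyl ether and the irreversible aromatisation should secure it.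

Step 8
Reactants: 14 7-hydroxy-2,2-dimethyl-5-[(2R)-2-(triisopropylsilyloxy)pentadecyl]-4H-1,3-benzodioxin-4-one
Product: 15 7-(benzyloxy)-2,2-dimethyl-5-[(2R)-2-(triisopropylsilyloxy)pentadecyl]-4H-1,3-benzodioxin-4-one
Conditions: BnBr, K2CO3, DMF, rt
Reagents that add atoms: benzyl bromide, BrCc1ccccc1
Why: Williamson etherification of the only free phenol, whose acidity is raised by the para ester carbonyl, while the other phenolic oxygen stays locked in the acetonide.

Step 9
Reactants: 15 7-(benzyloxy)-2,2-dimethyl-5-[(2R)-2-(triisopropylsilyloxy)pentadecyl]-4H-1,3-benzodioxin-4-one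
Product: 17 4-(benzyloxy)-2-hydroxy-6-[(2R)-2-(triisopropylsilyloxy)pentadecyl]benzaldehyde, via diisobutylaluminium hemiacetal 16 (not isolated)
Conditions: i-Bu2AlH (1.3 equiv), CH2Cl2, −78 °C; then aq. potassium sodium tartrate, rt
Reagents that add atoms: none
Why: Half-reduction of the aryl ester carbonyl by i-Bu2AlH at −78 °C gives the tetrahedral aluminium hemiacetal 16, which should hold until work-up and then collapse with loss of acetone to reveal the aldehyde and its ortho phenol together (ester-to-aldehyde partial reduction).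

Step 10
Reactants: 17 4-(benzyloxy)-2-hydroxy-6-[(2R)-2-(triisopropylsilyloxy)pentadecyl]benzaldehyde
Product: 18 4-(benzyloxy)-2-methoxy-6-[(2R)-2-(triisopropylsilyloxy)pentadecyl]benzaldehyde
Conditions: MeI, K2CO3, DMF, rt
Reagents that add atoms: iodomethane, CI
Why: Williamson O-methylation with MeI and K2CO3 in DMF overcomes the hydrogen bond between the phenol and the formyl group and fixes the future C3 methoxy group.

Step 11
Reactants: 18 4-(benzyloxy)-2-methoxy-6-[(2R)-2-(triisopropylsilyloxy)pentadecyl]benzaldehyde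
Product: 20 4-(benzyloxy)-2-methoxy-6-[(2R)-2-(triisopropylsilyloxy)pentadecyl]phenol, via aryl formate 19 (not isolated)
Conditions: mCPBA (1.3 equiv), CH2Cl2, 0 °C → rt; aq. Na2S2O3/NaHCO3 wash; then K2CO3 (cat.), MeOH, 0 °C
Reagents that add atoms: 3-chloroperoxybenzoic acid (mCPBA), OOC(=O)c1cccc(Cl)c1
Why: Dakin-type Baeyer–Villiger oxidation, in which the electron-rich 2,4-dialkoxy-6-alkylaryl group migrates in preference to hydrogen to give formate 19, followed by carbonate-catalysed methanolysis of the formate to the phenol.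

Step 12
Reactants: 20 4-(benzyloxy)-2-methoxy-6-[(2R)-2-(triisopropylsilyloxy)pentadecyl]phenol
Product: 21 4-(benzyloxy)-2-[(2R)-2-hydroxypentadecyl]-6-methoxyphenol
Conditions: HF·pyridine, pyridine, THF, 0 °C → rt, under argon
Reagents that add atoms: none
Why: Fluoride-mediated desilylation driven by the strength of the Si–F bond, run in the acidic HF·pyridine medium so that the oxidation-prone phenoxide of the para-alkoxyphenol is never formed and the benzyl and methyl ethers stay in place.

Step 13
Reactants: 21 4-(benzyloxy)-2-[(2R)-2-hydroxypentadecyl]-6-methoxyphenol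
Product: 22 (2R)-1-[2-acetoxy-5-(benzyloxy)-3-methoxyphenyl]pentadecan-2-yl acetate
Conditions: Ac2O (excess), pyridine, DMAP (cat.), CH2Cl2, rt
Reagents that add atoms: acetic anhydride, CC(=O)OC(C)=O
Why: Nucleophilic catalysis by DMAP (Steglich-type acylation with an anhydride) should acetylate both the secondary alcohol and the phenol flanked by two ortho substituents.

Step 14
Reactants: 22 (2R)-1-[2-acetoxy-5-(benzyloxy)-3-methoxyphenyl]pentadecan-2-yl acetate
Product: 23 (2R)-1-(2-acetoxy-5-hydroxy-3-methoxyphenyl)pentadecan-2-yl acetate (CNP0236046.1)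
Conditions: H2 (1 atm), 10% Pd/C, EtOAc, rt
Reagents that add atoms: none
Why: Hydrogenolysis of the benzyl aryl ether over Pd/C in an aprotic ester solvent frees the C5 phenol while leaving both acetates, the methyl ether and the stereocentre untouched.

**Compound list**

1 | tetradecanoyl chloride | CCCCCCCCCCCCCC(Cl)=O | starting material
2 | 2,2-dimethyl-1,3-dioxane-4,6-dione (Meldrum's acid) | CC1(C)OC(=O)CC(=O)O1 | starting material
3 | acyl Meldrum's acid, 5-(1-hydroxytetradecylidene)-2,2-dimethyl-1,3-dioxane-4,6-dione (not isolated) | CCCCCCCCCCCCCC(O)=C1C(=O)OC(C)(C)OC1=O | intermediate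
4 | methyl 3-oxohexadecanoate | CCCCCCCCCCCCCC(=O)CC(=O)OC | intermediate
5 | methyl (3R)-3-hydroxyhexadecanoate | CCCCCCCCCCCCC[C@H](CC(=O)OC)O | intermediate
6 | methyl (3R)-3-(triisopropylsilyloxy)hexadecanoate | CCCCCCCCCCCCC[C@H](CC(=O)OC)O[Si](C(C)C)(C(C)C)C(C)C | intermediate
7 | (3R)-N-methoxy-N-methyl-3-(triisopropylsilyloxy)hexadecanamide | CCCCCCCCCCCCC[C@H](CC(=O)N(C)OC)O[Si](C(C)C)(C(C)C)C(C)C | intermediate
8 | 2,2,6-trimethyl-4H-1,3-dioxin-4-one | CC1=CC(=O)OC(C)(C)O1 | starting material
9 | lithium dienolate of 8, lithium 2,2-dimethyl-6-methylidene-1,3-dioxin-4-olate (not isolated) | [Li+].C=C1C=C([O-])OC(C)(C)O1 | intermediate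
10 | 2,2-dimethyl-6-(2-oxopropyl)-4H-1,3-dioxin-4-one | CC(=O)CC1=CC(=O)OC(C)(C)O1 | intermediate
11 | dilithium dianion of 10 (not isolated) | [Li+].[Li+].C=C([O-])C=C1C=C([O-])OC(C)(C)O1 | intermediate
12 | 6-[(6R)-2,4-dioxo-6-(triisopropylsilyloxy)nonadecyl]-2,2-dimethyl-4H-1,3-dioxin-4-one | CCCCCCCCCCCCC[C@H](CC(=O)CC(=O)CC1=CC(=O)OC(C)(C)O1)O[Si](C(C)C)(C(C)C)C(C)C | intermediate
13 | aldol adduct, 5-hydroxy-2,2-dimethyl-5-[(2R)-2-(triisopropylsilyloxy)pentadecyl]-4a,5,6,7-tetrahydro-4H-1,3-benzodioxine-4,7-dione, ring sp3 centres unassigned (not isolated) | CCCCCCCCCCCCC[C@H](CC1(O)CC(=O)C=C2OC(C)(C)OC(=O)C12)O[Si](C(C)C)(C(C)C)C(C)C | intermediate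
14 | 7-hydroxy-2,2-dimethyl-5-[(2R)-2-(triisopropylsilyloxy)pentadecyl]-4H-1,3-benzodioxin-4-one | CCCCCCCCCCCCC[C@H](Cc1cc(O)cc2OC(C)(C)OC(=O)c12)O[Si](C(C)C)(C(C)C)C(C)C | intermediate
15 | 7-(benzyloxy)-2,2-dimethyl-5-[(2R)-2-(triisopropylsilyloxy)pentadecyl]-4H-1,3-benzodioxin-4-one | CCCCCCCCCCCCC[C@H](Cc1cc(OCc3ccccc3)cc2OC(C)(C)OC(=O)c12)O[Si](C(C)C)(C(C)C)C(C)C | intermediate
16 | diisobutylaluminium hemiacetal of 15 at C4, acetal carbon unassigned (not isolated) | CCCCCCCCCCCCC[C@H](Cc1cc(OCc3ccccc3)cc2OC(C)(C)OC(O[Al](CC(C)C)CC(C)C)c12)O[Si](C(C)C)(C(C)C)C(C)C | intermediate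
17 | 4-(benzyloxy)-2-hydroxy-6-[(2R)-2-(triisopropylsilyloxy)pentadecyl]benzaldehyde | CCCCCCCCCCCCC[C@H](Cc1cc(OCc2ccccc2)cc(O)c1C=O)O[Si](C(C)C)(C(C)C)C(C)C | intermediate
18 | 4-(benzyloxy)-2-methoxy-6-[(2R)-2-(triisopropylsilyloxy)pentadecyl]benzaldehyde | CCCCCCCCCCCCC[C@H](Cc1cc(OCc2ccccc2)cc(OC)c1C=O)O[Si](C(C)C)(C(C)C)C(C)C | intermediate
19 | 4-(benzyloxy)-2-methoxy-6-[(2R)-2-(triisopropylsilyloxy)pentadecyl]phenyl formate (not isolated) | CCCCCCCCCCCCC[C@H](Cc1cc(OCc2ccccc2)cc(OC)c1OC=O)O[Si](C(C)C)(C(C)C)C(C)C | intermediate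
20 | 4-(benzyloxy)-2-methoxy-6-[(2R)-2-(triisopropylsilyloxy)pentadecyl]phenol | CCCCCCCCCCCCC[C@H](Cc1cc(OCc2ccccc2)cc(OC)c1O)O[Si](C(C)C)(C(C)C)C(C)C | intermediate
21 | 4-(benzyloxy)-2-[(2R)-2-hydroxypentadecyl]-6-methoxyphenol | CCCCCCCCCCCCC[C@H](Cc1cc(OCc2ccccc2)cc(OC)c1O)O | intermediate
22 | (2R)-1-[2-acetoxy-5-(benzyloxy)-3-methoxyphenyl]pentadecan-2-yl acetate | CCCCCCCCCCCCC[C@H](Cc1cc(OCc2ccccc2)cc(OC)c1OC(C)=O)OC(C)=O | intermediate
23 | (2R)-1-(2-acetoxy-5-hydroxy-3-methoxyphenyl)pentadecan-2-yl acetate | CCCCCCCCCCCCC[C@H](Cc1cc(O)cc(OC)c1OC(C)=O)OC(C)=O | target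

**Step count**
Total: 14 steps. Longest linear sequence: 13 steps (steps 1–4 and 6–14 from tetradecanoyl chloride 1); step 5 is the only branch step.

**Steps most likely to fail**

Step 7 (key cyclisation). The enolised diketone may close through oxygen onto the dioxinone β-carbon, or lose the β-silyloxy group by elimination, faster than the C–C aldol closure; the carbinol may also dehydrate sluggishly. The fallback separates unmasking of the dioxinone from ring closure and uses a β-keto ester carbon as the nucleophile. It sets out from 12. Heating 12 in toluene with methanol at 110 °C (sealed vessel) expels acetone, and the acylketene is trapped as methyl (9R)-3,5,7-trioxo-9-(triisopropylsilyloxy)docosanoate F1. Treatment with Cs2CO3 in MeOH and acidification with AcOH should aromatise it to methyl 2,4-dihydroxy-6-[(2R)-2-(triisopropylsilyloxy)pentadecyl]benzoate F2. BnBr and K2CO3 in acetone alkylate the para hydroxyl, which is not hydrogen-bonded, to give methyl 4-(benzyloxy)-2-hydroxy-6-[(2R)-2-(triisopropylsilyloxy)pentadecyl]benzoate F3. MeI and K2CO3 in warm DMF give methyl 4-(benzyloxy)-2-methoxy-6-[(2R)-2-(triisopropylsilyloxy)pentadecyl]benzoate F4. LiAlH4 in THF reduces the ester to {4-(benzyloxy)-2-methoxy-6-[(2R)-2-(triisopropylsilyloxy)pentadecyl]phenyl}methanol F5, and MnO2 in CH2Cl2 oxidises the benzylic alcohol. The fallback comes back to the route at 18.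

Step 6 (dianion acylation). The dianion may act as a base on the α-methylene of the β-silyloxy amide, leading to loss of silanolate, or acyl transfer may stall and the sensitive product cyclise during work-up. The fallback replaces acylation by aldol addition and oxidation. It sets out from 6, which i-Bu2AlH in CH2Cl2 at −78 °C reduces to (3R)-3-(triisopropylsilyloxy)hexadecanal F6. Addition of dianion 11 at −78 °C gives 6-[(6R)-4-hydroxy-2-oxo-6-(triisopropylsilyloxy)nonadecyl]-2,2-dimethyl-4H-1,3-dioxin-4-one F7, as a mixture at the new carbinol carbon, which does not matter. Dess–Martin periodinane in CH2Cl2 oxidises the carbinol, and the fallback comes back to the route at 12.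

Step 9 (half-reduction). The aluminium hemiacetal may collapse before the quench, so that the aldehyde is reduced further to the benzylic alcohol, or hydride delivery to a carbonyl flanked by two ortho substituents may be slow. The fallback reduces fully and re-oxidises. It sets out from 15, which LiAlH4 in THF at 0 °C reduces to 5-(benzyloxy)-2-(hydroxymethyl)-3-[(2R)-2-(triisopropylsilyloxy)pentadecyl]phenol F8. MnO2 in CH2Cl2 then oxidises only the benzylic alcohol, and the fallback comes back to the route at 17.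

**Further compounds**
F1 | step 7 | methyl (9R)-3,5,7-trioxo-9-(triisopropylsilyloxy)docosanoate | CCCCCCCCCCCCC[C@H](CC(=O)CC(=O)CC(=O)CC(=O)OC)O[Si](C(C)C)(C(C)C)C(C)C
F2 | step 7 | methyl 2,4-dihydroxy-6-[(2R)-2-(triisopropylsilyloxy)pentadecyl]benzoate | CCCCCCCCCCCCC[C@H](Cc1cc(O)cc(O)c1C(=O)OC)O[Si](C(C)C)(C(C)C)C(C)C
F3 | step 7 | methyl 4-(benzyloxy)-2-hydroxy-6-[(2R)-2-(triisopropylsilyloxy)pentadecyl]benzoate | CCCCCCCCCCCCC[C@H](Cc1cc(OCc2ccccc2)cc(O)c1C(=O)OC)O[Si](C(C)C)(C(C)C)C(C)C
F4 | step 7 | methyl 4-(benzyloxy)-2-methoxy-6-[(2R)-2-(triisopropylsilyloxy)pentadecyl]benzoate | CCCCCCCCCCCCC[C@H](Cc1cc(OCc2ccccc2)cc(OC)c1C(=O)OC)O[Si](C(C)C)(C(C)C)C(C)C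
F5 | step 7 | {4-(benzyloxy)-2-methoxy-6-[(2R)-2-(triisopropylsilyloxy)pentadecyl]phenyl}methanol | CCCCCCCCCCCCC[C@H](Cc1cc(OCc2ccccc2)cc(OC)c1CO)O[Si](C(C)C)(C(C)C)C(C)C
F6 | step 6 | (3R)-3-(triisopropylsilyloxy)hexadecanal | CCCCCCCCCCCCC[C@H](CC=O)O[Si](C(C)C)(C(C)C)C(C)C
F7 | step 6 | 6-[(6R)-4-hydroxy-2-oxo-6-(triisopropylsilyloxy)nonadecyl]-2,2-dimethyl-4H-1,3-dioxin-4-one | CCCCCCCCCCCCC[C@H](CC(O)CC(=O)CC1=CC(=O)OC(C)(C)O1)O[Si](C(C)C)(C(C)C)C(C)C
F8 | step 9 | 5-(benzyloxy)-2-(hydroxymethyl)-3-[(2R)-2-(triisopropylsilyloxy)pentadecyl]phenol | CCCCCCCCCCCCC[C@H](Cc1cc(OCc2ccccc2)cc(O)c1CO)O[Si](C(C)C)(C(C)C)C(C)C
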